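**Retrosynthetic overview**
1. Justin C (18) ⇐ triacetate 16: one hydrogenolysis removes the benzylic acetate and the phenol benzyl ether.
2. 16 ⇐ triol 15 ⇐ hydroxy lactone 14 (LiAlH4, then Ac2O).
3. Key C–C bond: 14 ⇐ lithium enolate of (R)-lactone 10 + aldehyde 12, an intermolecular aldol that joins the two aryl halves trans to the existing benzyl group.
4. 10 ⇐ Evans alkylation of N-acyl oxazolidinone 4 with tert-butyl bromoacetate 5, then LiBH4 and acid lactonisation.
5. Rings: both arenes are bought; the only ring made is the temporary γ-lactone (step 4), which is opened again in step 7.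

Assumption: the carbinol carbon created in the aldol is removed in the last step, so 14–17 are carried as mixtures of epimers at that carbon and their SMILES leave it undefined; all other stereocentres are defined.

**Step 1**
Reactants: 1 3-(3,4-dimethoxyphenyl)propanoic acid; 2 (S)-4-benzyl-1,3-oxazolidin-2-one
Product: 4 (4S)-4-benzyl-3-[3-(3,4-dimethoxyphenyl)propanoyl]-1,3-oxazolidin-2-one, via mixed pivalic anhydride 3 (not isolated)
Conditions: PivCl (1.1 equiv), Et3N (2.5 equiv), THF, −20 °C, 1 h; then LiCl (1.1 equiv), 2, −20 °C → rt, 12 h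
Reagents that add atoms: none
Why: N-acylation of the oxazolidinone through the mixed anhydride (LiCl/Et3N activation) occurs at the unhindered arylpropanoyl carbonyl and touches no stereocentre.

**Step 2**
Reactants: 4 (4S)-4-benzyl-3-[3-(3,4-dimethoxyphenyl)propanoyl]-1,3-oxazolidin-2-one; 5 tert-butyl bromoacetate
Product: 7 tert-butyl (3R)-3-{[(4S)-4-benzyl-2-oxo-1,3-oxazolidin-3-yl]carbonyl}-4-(3,4-dimethoxyphenyl)butanoate, via sodium Z-enolate 6 (not isolated)
Conditions: NaHMDS (1.1 equiv), THF, −78 °C, 1 h; then 5 (1.5 equiv), −78 → −40 °C, 3 h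
Reagents that add atoms: none
Why: Evans asymmetric alkylation, in which the chelated Z-enolate is shielded on one face by the C4 benzyl group of the (S)-auxiliary, so the bromoacetate adds to the opposite face and sets the (3R) centre (dr typically ≥95:5, minor isomer removed by chromatography).

**Step 3**
Reactants: 7 tert-butyl (3R)-3-{[(4S)-4-benzyl-2-oxo-1,3-oxazolidin-3-yl]carbonyl}-4-(3,4-dimethoxyphenyl)butanoate
Product: 8 tert-butyl (3R)-4-(3,4-dimethoxyphenyl)-3-(hydroxymethyl)butanoate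
Conditions: LiBH4 (1.5 equiv), MeOH (1.5 equiv), THF, 0 °C, 2 h
Reagents that add atoms: none
Why: Reductive cleavage of the auxiliary, since LiBH4 reduces the activated imide carbonyl much faster than the hindered tert-butyl ester; the stereocentre is untouched and the auxiliary is recovered.

**Step 4**
Reactants: 8 tert-butyl (3R)-4-(3,4-dimethoxyphenyl)-3-(hydroxymethyl)butanoate
Product: 10 (4R)-4-(3,4-dimethoxybenzyl)dihydrofuran-2(3H)-one, via hydroxy acid 9 (not isolated)
Conditions: TFA/CH2Cl2 (1:4), 0 °C → rt, 3 h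
Reagents that add atoms: none
Why: Acidolysis of the tert-butyl ester followed by spontaneous acid-catalysed γ-lactonisation (intramolecular Fischer esterification); the stereocentre is not involved.

**Step 5**
Reactants: 11 syringaldehyde (4-hydroxy-3,5-dimethoxybenzaldehyde)
Product: 12 4-(benzyloxy)-3,5-dimethoxybenzaldehyde
Conditions: BnBr (1.2 equiv), K2CO3 (2 equiv), DMF, 60 °C, 4 h
Reagents that add atoms: benzyl bromide, BrCc1ccccc1
Why: Williamson ether synthesis on the phenoxide; the non-enolisable aldehyde is inert to K2CO3.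

**Step 6 (key step)**
Reactants: 10 (4R)-4-(3,4-dimethoxybenzyl)dihydrofuran-2(3H)-one; 12 4-(benzyloxy)-3,5-dimethoxybenzaldehyde
Product: 14 (3S,4R)-3-{[4-(benzyloxy)-3,5-dimethoxyphenyl](hydroxy)methyl}-4-(3,4-dimethoxybenzyl)dihydrofuran-2(3H)-one (trans; both carbinol epimers), via lithium lactone enolate 13 (not isolated)
Conditions: LDA (1.15 equiv), THF, −78 °C, 45 min; then 12 (1.1 equiv), −78 °C, 2 h; AcOH (1.5 equiv) in THF at −78 °C
Reagents that add atoms: none
Why: Intermolecular aldol addition of a lactone lithium enolate to a non-enolisable aldehyde, in which the aldehyde approaches anti to the C4 benzyl group and so sets the trans (3S,4R) ring relationship; the carbinol configuration is irrelevant because that centre is removed in step 9.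

**Step 7**
Reactants: 14 (3S,4R)-3-{[4-(benzyloxy)-3,5-dimethoxyphenyl](hydroxy)methyl}-4-(3,4-dimethoxybenzyl)dihydrofuran-2(3H)-one
Product: 15 (2R,3R)-2-{[4-(benzyloxy)-3,5-dimethoxyphenyl](hydroxy)methyl}-3-(3,4-dimethoxybenzyl)butane-1,4-diol
Conditions: LiAlH4 (3 equiv), THF, 0 °C → rt, 2 h (lactone added to the hydride); Fieser work-up
Reagents that add atoms: none
Why: LiAlH4 reduction of the lactone to the 1,4-diol, which removes the only carbonyl and so freezes the two backbone centres as (2R,3R); the benzyl ether is inert.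

**Step 8**
Reactants: 15 (2R,3R)-2-{[4-(benzyloxy)-3,5-dimethoxyphenyl](hydroxy)methyl}-3-(3,4-dimethoxybenzyl)butane-1,4-diol
Product: 16 (2R,3R)-2-{(acetyloxy)[4-(benzyloxy)-3,5-dimethoxyphenyl]methyl}-3-(3,4-dimethoxybenzyl)butane-1,4-diyl diacetate
Conditions: Ac2O (6 equiv), pyridine, DMAP (0.1 equiv), CH2Cl2, 0 °C → rt, 4 h
Reagents that add atoms: acetic anhydride, CC(=O)OC(C)=O
Why: DMAP-catalysed acetylation esterifies the two primary and the benzylic hydroxyl, while the phenol stays masked as its benzyl ether and cannot be acetylated.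

**Step 9**
Reactants: 16 (2R,3R)-2-{(acetyloxy)[4-(benzyloxy)-3,5-dimethoxyphenyl]methyl}-3-(3,4-dimethoxybenzyl)butane-1,4-diyl diacetate
Product: 18 Justin C [(2R,3R)-2-(3,4-dimethoxybenzyl)-3-(4-hydroxy-3,5-dimethoxybenzyl)butane-1,4-diyl diacetate], via phenol triacetate 17 (not isolated)
Conditions: H2 (3 atm), 10% Pd/C, EtOAc/AcOH (3:1), rt, 12–24 h
Reagents that add atoms: none
Why: Catalytic hydrogenolysis first cleaves the aryl benzyl ether and then the electron-rich benzylic C–OAc bond, while the primary acetates are inert and neither stereocentre is next to a carbonyl, so (2R,3R) is retained.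

**Compound list**
1 | 3-(3,4-dimethoxyphenyl)propanoic acid | COc1ccc(CCC(=O)O)cc1OC | starting material
2 | (S)-4-benzyl-1,3-oxazolidin-2-one | O=C1N[C@@H](Cc2ccccc2)CO1 | starting material
3 | 3-(3,4-dimethoxyphenyl)propanoic pivalic anhydride (formed in the flask) | COc1ccc(CCC(=O)OC(=O)C(C)(C)C)cc1OC | intermediate
4 | (4S)-4-benzyl-3-[3-(3,4-dimethoxyphenyl)propanoyl]-1,3-oxazolidin-2-one | COc1ccc(CCC(=O)N2[C@@H](Cc3ccccc3)COC2=O)cc1OC | intermediate
5 | tert-butyl bromoacetate | CC(C)(C)OC(=O)CBr | starting material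
6 | sodium (Z)-enolate of 4 (formed in the flask) | [Na+].[O-]/C(=C\Cc1ccc(OC)c(OC)c1)N1[C@@H](Cc2ccccc2)COC1=O | intermediate
7 | tert-butyl (3R)-3-{[(4S)-4-benzyl-2-oxo-1,3-oxazolidin-3-yl]carbonyl}-4-(3,4-dimethoxyphenyl)butanoate | CC(C)(C)OC(=O)C[C@@H](Cc1ccc(OC)c(OC)c1)C(=O)N1[C@@H](Cc2ccccc2)COC1=O | intermediate
8 | tert-butyl (3R)-4-(3,4-dimethoxyphenyl)-3-(hydroxymethyl)butanoate | CC(C)(C)OC(=O)C[C@@H](Cc1ccc(OC)c(OC)c1)CO | intermediate
9 | (3R)-4-(3,4-dimethoxyphenyl)-3-(hydroxymethyl)butanoic acid (formed in the flask) | OC(=O)C[C@@H](Cc1ccc(OC)c(OC)c1)CO | intermediate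
10 | (4R)-4-(3,4-dimethoxybenzyl)dihydrofuran-2(3H)-one | O=C1C[C@@H](Cc2ccc(OC)c(OC)c2)CO1 | intermediate
11 | syringaldehyde (4-hydroxy-3,5-dimethoxybenzaldehyde) | COc1cc(C=O)cc(OC)c1O | starting material
12 | 4-(benzyloxy)-3,5-dimethoxybenzaldehyde | COc1cc(C=O)cc(OC)c1OCc1ccccc1 | intermediate
13 | lithium enolate of lactone 10 (formed in the flask) | [Li+].[O-]C1=C[C@@H](Cc2ccc(OC)c(OC)c2)CO1 | intermediate
14 | (3S,4R)-3-{[4-(benzyloxy)-3,5-dimethoxyphenyl](hydroxy)methyl}-4-(3,4-dimethoxybenzyl)dihydrofuran-2(3H)-one, trans, carbinol epimers | O=C1OC[C@H](Cc2ccc(OC)c(OC)c2)[C@H]1C(O)c3cc(OC)c(OCc4ccccc4)c(OC)c3 | intermediate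
15 | (2R,3R)-2-{[4-(benzyloxy)-3,5-dimethoxyphenyl](hydroxy)methyl}-3-(3,4-dimethoxybenzyl)butane-1,4-diol, carbinol epimers | OC[C@H](Cc1ccc(OC)c(OC)c1)[C@H](CO)C(O)c1cc(OC)c(OCc2ccccc2)c(OC)c1 | intermediate
16 | (2R,3R)-2-{(acetyloxy)[4-(benzyloxy)-3,5-dimethoxyphenyl]methyl}-3-(3,4-dimethoxybenzyl)butane-1,4-diyl diacetate, benzylic epimers | CC(=O)OC[C@H](Cc1ccc(OC)c(OC)c1)[C@H](COC(C)=O)C(OC(C)=O)c1cc(OC)c(OCc2ccccc2)c(OC)c1 | intermediate
17 | (2R,3R)-2-[(acetyloxy)(4-hydroxy-3,5-dimethoxyphenyl)methyl]-3-(3,4-dimethoxybenzyl)butane-1,4-diyl diacetate (formed in the flask) | CC(=O)OC[C@H](Cc1ccc(OC)c(OC)c1)[C@H](COC(C)=O)C(OC(C)=O)c1cc(OC)c(O)c(OC)c1 | intermediate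
18 | Justin C, (2R,3R)-2-(3,4-dimethoxybenzyl)-3-(4-hydroxy-3,5-dimethoxybenzyl)butane-1,4-diyl diacetate | COc1ccc(C[C@@H](COC(C)=O)[C@H](COC(C)=O)Cc2cc(OC)c(O)c(OC)c2)cc1OC | target

**Totals**
Total step count: 9. Longest linear sequence: 8 steps (steps 1, 2, 3, 4, 6, 7, 8, 9 from acid 1); step 5 is a one-step side branch.

**Three steps most likely to fail, with fallbacks**

Step 6 (aldol). The addition is reversible and the electron-rich aldehyde is a weak electrophile, so conversion may be low or retro-aldol may occur on warming. The fallback sets out from 10 and comes back at 14. Commercial methyl syringate is benzylated (BnBr, K2CO3, DMF) to methyl 4-(benzyloxy)-3,5-dimethoxybenzoate F1. F1 is added to the lithium enolate of 10 made with 2.2 equiv of LDA (THF, −78 → 0 °C). This crossed Claisen condensation is driven to completion by deprotonation of the β-keto lactone and gives, after acidic quench, the thermodynamically preferred trans keto lactone (3S,4R)-3-[4-(benzyloxy)-3,5-dimethoxybenzoyl]-4-(3,4-dimethoxybenzyl)dihydrofuran-2(3H)-one F2. NaBH4 in MeOH/THF at −20 °C then reduces only the ketone and delivers 14.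

Step 7 (LiAlH4 on the β-hydroxy lactone). The metal alkoxide of 14 may undergo retro-aldol before the lactone is reduced. The fallback sets out from 14 and comes back at 15. The carbinol is first capped with TBSOTf/2,6-lutidine (CH2Cl2, −78 → 0 °C) to give (3S,4R)-3-{[4-(benzyloxy)-3,5-dimethoxyphenyl][(tert-butyldimethylsilyl)oxy]methyl}-4-(3,4-dimethoxybenzyl)dihydrofuran-2(3H)-one F3, which cannot fragment. LiAlH4 in THF at 0 °C gives (2R,3R)-2-{[4-(benzyloxy)-3,5-dimethoxyphenyl][(tert-butyldimethylsilyl)oxy]methyl}-3-(3,4-dimethoxybenzyl)butane-1,4-diol F4. TBAF in THF removes the silyl group (wherever it may have migrated) and gives 15.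

Step 9 (double hydrogenolysis). After the fast O-debenzylation the benzylic acetate may cleave sluggishly, or the catalyst may stall. The fallback sets out from 14 and comes back at 18, moving the deoxygenation to the lactone stage and giving up the benzyl protection. H2, Pd/C, AcOH with catalytic HClO4 removes the benzylic hydroxyl and the benzyl ether of 14 to give (3R,4R)-4-(3,4-dimethoxybenzyl)-3-(4-hydroxy-3,5-dimethoxybenzyl)dihydrofuran-2(3H)-one F5. LiAlH4 in THF gives (2R,3R)-2-(3,4-dimethoxybenzyl)-3-(4-hydroxy-3,5-dimethoxybenzyl)butane-1,4-diol F6. Ac2O/pyridine/DMAP gives (2R,3R)-2-[4-(acetyloxy)-3,5-dimethoxybenzyl]-3-(3,4-dimethoxybenzyl)butane-1,4-diyl diacetate F7. Pyrrolidine (CH2Cl2, 0 °C → rt) selectively aminolyses the far more reactive aryl acetate and leaves the two primary acetates, giving 18.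

**Further compounds**
F1 | step 6 | methyl 4-(benzyloxy)-3,5-dimethoxybenzoate | COC(=O)c1cc(OC)c(OCc2ccccc2)c(OC)c1
F2 | step 6 | (3S,4R)-3-[4-(benzyloxy)-3,5-dimethoxybenzoyl]-4-(3,4-dimethoxybenzyl)dihydrofuran-2(3H)-one | O=C1OC[C@H](Cc2ccc(OC)c(OC)c2)[C@H]1C(=O)c3cc(OC)c(OCc4ccccc4)c(OC)c3
F3 | step 7 | (3S,4R)-3-{[4-(benzyloxy)-3,5-dimethoxyphenyl][(tert-butyldimethylsilyl)oxy]methyl}-4-(3,4-dimethoxybenzyl)dihydrofuran-2(3H)-one | O=C1OC[C@H](Cc2ccc(OC)c(OC)c2)[C@H]1C(O[Si](C)(C)C(C)(C)C)c3cc(OC)c(OCc4ccccc4)c(OC)c3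
F4 | step 7 | (2R,3R)-2-{[4-(benzyloxy)-3,5-dimethoxyphenyl][(tert-butyldimethylsilyl)oxy]methyl}-3-(3,4-dimethoxybenzyl)butane-1,4-diol | OC[C@H](Cc1ccc(OC)c(OC)c1)[C@H](CO)C(O[Si](C)(C)C(C)(C)C)c1cc(OC)c(OCc2ccccc2)c(OC)c1
F5 | step 9 | (3R,4R)-4-(3,4-dimethoxybenzyl)-3-(4-hydroxy-3,5-dimethoxybenzyl)dihydrofuran-2(3H)-one | O=C1OC[C@H](Cc2ccc(OC)c(OC)c2)[C@H]1Cc3cc(OC)c(O)c(OC)c3
F6 | step 9 | (2R,3R)-2-(3,4-dimethoxybenzyl)-3-(4-hydroxy-3,5-dimethoxybenzyl)butane-1,4-diol | OC[C@H](Cc1ccc(OC)c(OC)c1)[C@H](CO)Cc1cc(OC)c(O)c(OC)c1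
F7 | step 9 | (2R,3R)-2-[4-(acetyloxy)-3,5-dimethoxybenzyl]-3-(3,4-dimethoxybenzyl)butane-1,4-diyl diacetate | CC(=O)OC[C@H](Cc1ccc(OC)c(OC)c1)[C@H](COC(C)=O)Cc1cc(OC)c(OC(C)=O)c(OC)c1
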